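All runs come from a simulation from invented constants; scatter was added.

You have to decide how far apart to set the 3 portions of partner when 50 mM of free catalyst is to turn starting material into product within 20 min.

| flask | starting material | partner | free catalyst | remark | time |
|---|---|---|---|---|---|
| south-west | 0.50 M | 0.475 M (in portions, 3) | 25 mM | run made earlier; portions every 2.0 min |  |
| north | 0.50 M | 0.475 M (in portions, 3) | 100 mM | run made earlier; portions every 2.0 min |  |
| ochre | 0.50 M | 0.475 M (in portions, 3) | 50 mM | the portions of partner follow each other after 2.0 min, the first at the start | 20 min |
| amber | 0.50 M | 0.475 M (in portions, 3) | 50 mM | the portions of partner follow each other after 3.0 min, the first at the start | 20 min |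
| blue | 0.50 M | 0.475 M (in portions, 3) | 50 mM | the portions of partner follow each other after 5.0 min, the first at the start | 20 min |
| green | 0.50 M | 0.475 M (in portions, 3) | 50 mM | the portions of partner follow each other after 6.0 min, the first at the start | 20 min |
| grey | 0.50 M | 0.475 M (in portions, 3) | 50 mM | the portions of partner follow each other after 10 min, the first at the start | 20 min |

| run | time / min | product / % |
|---|---|---|
| south-west | 5.00 | 6.6 |
| south-west | 10.0 | 11.5 |
| south-west | 15.0 | 13.3 |
| south-west | 20.0 | 15.0 |
| south-west | 25.0 | 16.1 |
| north | 2.00 | 5.6 |
| north | 6.00 | 24.0 |
| north | 12.0 | 39.5 |
| north | 15.0 | 40.9 |
| north | 25.0 | 42.8 |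

(readings scatter by 0.5 percentage points)

1. [product] at the end for ochre, amber, blue, green, grey, in this order
2. how that number moves from the first to the last of them (hardly changes / falls, then rises / falls all the way / rises all the way / rises, then falls)

- "hardly changes" means that all values lie within two and a half points (for a concentration: within two and a half percent of the largest)

Which numbers must you know well? The charges are the same in each flask of the row, so they do not separate its points. The level of the row comes from the plateaus of the earlier runs, and a slip of one scatter, 0.5 percentage points, on the south-west plateau of 16.1% is a small one. The sensitive number is how quickly product stops arriving after the last portion. Green has 8.00 min left after that portion, and a tail half-life of 3.00 min rather than 4.00 min moves its unfinished share from 15.7% to 25.0%. Ochre has 16.0 min left, so the same change moves it from 2.48% to 6.25%.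

Now the numbers themselves. The south-west run levels near 0.0805 M and the north run near 0.214 M, though partner, the limiting reagent by charge, was charged at 0.475 M. Product per catalyst reads 3.22 in the south-west run, more than the 2.14 of the north run. My reading, as an assumption, is that partner goes elsewhere, and more readily where it stands concentrated. Since 50 mM lies midway by ratio between the two catalyst levels, I take the root of the two plateaus for ochre, 0.131 M, and I expect wider spacing to start above that.

For the late end, the readings give 2.39 min in the north run and 4.84 min in the south-west run. Their root is 3.40 min, the tail half-life, the time in which the product still to come halves once the last portion is in. Green then leaves 19.6% unfinished, while grey has 0 min left after its last portion. So I commit to a row that rises from ochre and then falls to grey.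

The forecast differs, holding that “the catalyst dies”: 0.133 M, 0.131 M, 0.124 M, 0.121 M, 0.102 M, so falls all the way. The flasks give 0.130 M, 0.143 M, 0.157 M, 0.158 M, 0.123 M, so rises, then falls.

    2 partner → homo dimer (k = 2.10 L mol⁻¹ min⁻¹)
    starting material + catalyst intermediate B ⇌ catalyst intermediate C (K = 0.910 L mol⁻¹, k = 2.20 L mol⁻¹ min⁻¹)
    catalyst intermediate A ⇌ catalyst intermediate B (K = 2.60, k = 2.50 min⁻¹)
    catalyst intermediate C → free catalyst + product (k = 18.0 min⁻¹)
    partner + free catalyst → catalyst intermediate A (k = 5.60 L mol⁻¹ min⁻¹)

Grey ends at 0.123 M because two things act together: the path from two partner to homo dimer, without which it reaches 0.224 M, and the reading at 20.0 min, against 0.195 M at 200 min. That late gain of 0.0725 M is what grey still owes with no time left. Blue has 10.0 min after its last portion, so a tail half-life of 3.40 min leaves 13.0% of its product still to come. Blue's product, in percent of the starting material charged, stood at 17.6% at 10.0 min, 31.4% at 20.0 min and 33.8% at 200 min, so the share still to come at the end was 14.6%.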